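The constants you are handed are three charges: substrate 0.40 M, partner 1.00 M, catalyst 0.80 mM. Everything below is in fractions of those charges.

in all of them: substrate 0.40 M

|  | partner | catalyst | remark | time |
|---|---|---|---|---|
| north-east | 1 M | 0.80 mM | the very flask that is asked about, followed so far |  |
| south | 1 M | 0.40 mM | run made earlier |  |
| flask | 1.00 M | 0.80 mM |  | 8.0 d |

north-east run (percent of the substrate charged)

| time / d | product / % | substrate / % |
|---|---|---|
| 0.500 | 33 | 68 |
| 1.67 | 32 | 66 |
| 3.00 | 28 | 73 |
| 4.00 | 28 | 76 |
| 6.00 | 19 | 78 |
| 8.00 | 16 | 85 |

south run (percent of the substrate charged)

| time / h | product / % | substrate / % |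
|---|---|---|
| 8.00 | 17 | 78 |
| 15.0 | 20 | 80 |
| 20.0 | 21 | 81 |
| 30.0 | 22 | 79 |
| 40.0 | 23 | 78 |

(each reading ± 2 percentage points)

- ash: at 8.0 d take out 90% of the product then present, then wait 4.0 d
- larch: change nothing and wait 4.0 d more
- elm: at 8.0 d add partner, 50.0% of the amount charged, then wait 4.0 d
- birch: at 8.0 d add catalyst, 100% of the amount charged, then wait 4.0 d

- product taken out counts as made
- the numbers in the tables scatter by 2 percentage points (one standard deviation)
- additions bring no volume worth counting

* product, in percent of the substrate first charged, at 8.0 d
* which option adds most product ("none" when 2 percentage points or less is all one gets) (ash / larch / elm / birch / none)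
* product present, with what was taken out counted in, in percent of the substrate first charged, after ash
* product present, with what was taken out counted in, in percent of the substrate first charged, after elm

My ledger for partner, taking one partner per product:

- **Into product.** The north-east run reads 33% of the substrate as product at 0.500 d, which is 13.2% of the partner charge.
- **Into a loss.** The south run, with 0.40 mM of catalyst, reads 23% at 40.0 h, lower than the north-east 33%. A catalyst moves no equilibrium, so I read a race and book the remaining 86.8% of partner to a loss that does not need catalyst. I treat partner as the limiting reagent, though substrate still reads 68%.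
- **Back out of product.** In the north-east run, product then sinks to 16% at 8.00 d while substrate climbs to 85%. That gives 0.0965 d⁻¹, the fade: the net first-order rate, read from these two readings, at which product falls back to substrate.
- **Closing the books.** I take 16% for now, give or take 2 percentage points. Over 4.0 d the fade keeps 68.0%, so larch ends at 10.9%. I book no regrowth after ash, which gives 15.5%. Birch, if the fade scales with catalyst, gives 7.39%.
- **Elm, in two rounds.** A whole charge of partner read 33% in the north-east run, so I book 16.5% for an addition of 50.0% of the charge. Putting back the substrate standing, 85%, gives 14.0%. With the fade on the sum, elm ends at 20.4%, above my other three.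
- **The forecast.** It says 16.5% for now, 24% after ash and 22% after elm, and it picks ash: “Ash is the more robust choice, though its lead over elm is narrow.” We part on ash, where I reckon 15.5%.
- **The flask.** It gives 15.6% for now, 15.1% after ash and 21.6% after elm, and the pick is elm.

    substrate + partner + catalyst ⇌ product + catalyst, rate k1*[substrate]*[partner]*[catalyst] forward; the back reaction follows from the equilibrium constant (K = 17.0 L mol⁻¹, k = 116 L² mol⁻² h⁻¹)
    partner → decomposed reagent (k = 0.169 h⁻¹)

At 8.00 d this flask holds 0.174% of its partner, and partner goes to decomposed reagent 5.4 times as fast as it goes into product by the forward step alone. On 15.6%, the fade predicts a loss of 5 points under larch, and the flask loses 5.5 points. Carried from the first north-east reading to the neighbouring flask read at 3.0 d, the fade gives 25.9%, and that flask holds 27.2%.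

The data stem from a simulated flask from invented constants, and the scatter is random.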